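The constants were hidden, so I started from what blue and green showed.

| setting | blue | green | west | north | south-west | north-west | east |
|---|---|---|---|---|---|---|---|
| starting material | 0.095 M | 0.095 M | 0.095 M (in portions, 4, over 3.0 h) | 0.095 M | 0.095 M | 0.095 M | 0.095 M |
| second substrate | 0.0475 M | 0.0475 M | 0.0475 M | 0.0475 M (fed, over 3.0 h) | 0.0475 M | 0.0475 M (fed, over 3.0 h) | 0.0475 M |
| capture agent | 9.5 mM | 9.5 mM | 9.50 mM | 9.50 mM | 9.50 mM | 9.50 mM | 9.50 mM |
| free catalyst | 4.8 mM | 7.2 mM | 4.8 mM | 4.8 mM | 4.8 mM | 4.8 mM | 4.8 mM |
| temperature | 50 °C | 50 °C | 50 °C |  | 50 °C | 50 °C |  |
| remark | run made earlier | run made earlier | first portion at the start, last at 3.0 h | the addition at 20 °C, then warmed to 50 °C; the feed brings no volume worth counting | everything together at the start | all else is in the flask from the start; the feed brings no volume worth counting | everything together at the start at 20 °C, warmed to 50 °C at 3.0 h |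
| time |  |  | 4.0 h | 4.0 h | 4.0 h | 4.0 h | 4.0 h |

- blue (time / h: target / %): 0.833: 26; 1.50: 30; 2.50: 34; 3.00: 30; 4.00: 33
- green (time / min: target / %): 2.00: 5; 4.00: 8; 6.00: 9; 12.0: 17; 25.0: 27

(scatter of a reading: 2 percentage points)

- the analysis behind the earlier runs scatters by 2 percentage points, standard deviation
- candidate steps: starting material + free catalyst <-> catalyst intermediate A; free catalyst + target -> free catalyst + over-reaction product; second substrate + free catalyst <-> catalyst intermediate B; catalyst intermediate B + capture agent -> trapped intermediate; catalyst intermediate A -> free catalyst + target; catalyst intermediate B -> free catalyst + second product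
- the earlier runs do not show what temperature does; that part of a forecast is a guess

1. the flask that comes out highest in amount of target, in percent of the starting material charged, or "all alike" when all lie within 1.5 percentage points (west / north / south-west / north-west / east / all alike)
2. target at the end, in percent of the starting material charged, west
3. target at the end, in percent of the starting material charged, north
4. target at the end, in percent of the starting material charged, south-west
5. target at the end, in percent of the starting material charged, north-west
6. target at the end, in percent of the starting material charged, east

Blue read 30% at 1.50 h and 33% at 4.00 h, so it had stopped with 67.0% of the starting material unconverted. My working assumption was a catalyst that dies. Catalyst intermediate B can be caught by the capture agent, and blue holds more capture agent than catalyst.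

I treated target formation as pseudo-first-order in starting material, with a rate constant proportional to the catalyst alive. I called the sum of that rate constant over time the exposure, E. It equals the logarithm of the charged over the remaining c(starting material). Blue's final exposure was 0.400.

Green had the same c(second substrate) and c(capture agent), so I assumed the same lifetime. Its final exposure then scaled with the catalyst, to 0.601. With exponential death, the share of final exposure reached by a time t is one minus exp(−t/τ). Green's reading at 12.0 min gave 32.3 min, the catalyst lifetime τ at the full charge of second substrate. I put it back as a test on a reading I had not used: green at 25.0 min came to 27.7%, and the reading was 27%.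

Then I turned to north-west. I assumed the death rate was proportional to c(second substrate), and that c(second substrate) rose in line with the feed over its time T of 3.0 h. The surviving share then falls as a bell curve, and its sum over time is a working time L = √(π τ T/2), here 1.59 h. That is shorter than the feed, so the sum is nearly whole by the feed's end. Blue's working time was τ, so north-west's exposure was 1.18 and its conversion 69.3%. I took no deduction for over-reaction, so I expected more target than blue's 33%. τ was read at 50 °C, so it says nothing about the cold stages of north and east.

The forecast named north-west highest. It gave west 11%, north 38%, south-west 32%, north-west 58% and east 32%. Its ground for north-west was that “feeding keeps second substrate low”. My figure stood above its 58%.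

The simulation put north-west highest, at 72.3%. West gave 11.5%, north 22.9%, south-west 33.8% and east 10.7%.

    starting material + free catalyst ⇌ catalyst intermediate A (K = 7.49 M⁻¹, k = 0.0565 M⁻¹ s⁻¹, Ea = 61.0 kJ mol⁻¹, ΔH = −51.0 kJ mol⁻¹)
    free catalyst + target → free catalyst + over-reaction product (k = 0.00215 M⁻¹ s⁻¹, Ea = 84.0 kJ mol⁻¹)
    second substrate + free catalyst ⇌ catalyst intermediate B (K = 24.0 M⁻¹, k = 0.0786 M⁻¹ s⁻¹, Ea = 44.0 kJ mol⁻¹, ΔH = −20.0 kJ mol⁻¹)
    catalyst intermediate B + capture agent → trapped intermediate (k = 0.555 M⁻¹ s⁻¹, Ea = 43.0 kJ mol⁻¹)
    catalyst intermediate A → free catalyst + target (k = 0.143 s⁻¹, Ea = 91.0 kJ mol⁻¹)
    catalyst intermediate B → free catalyst + second product (k = 0.0110 s⁻¹, Ea = 83.0 kJ mol⁻¹)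
    (constants at 50 °C)

In north-west, 25.2% of the starting material remained at 4.00 h. That is an exposure of 1.38, against the 1.18 I had drawn from τ = 32.3 min. The conversion I reckoned lay 5.5 percentage points below the flask's.

Take a neighbour like north-west but with 0.12 M of second substrate. On my assumption, τ there comes to 12.8 min, L to 1.00 h, the exposure to 0.743 and the conversion to 52.4%. The computed neighbour gave 54.1% of target, with 45.0% of the starting material left.

(The numbers in the tables were computed for substances that don't exist; noise was put on by code.)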